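How much isomer of the product and how much target stand in this flask after 3.0 h?

| flask | substrate | reagent | other conformer | remark | time |
|---|---|---|---|---|---|
| east | 0.0020 M | 2 mM | 0.20 mM | the very flask that is asked about, followed so far |  |
| flask | 0.0020 M | 2.00 mM | 0.200 mM |  | 3.0 h |

east run (percent of the substrate and other conformer together charged)

| time / min | isomer of the product / % | target / % |
|---|---|---|
| 4.00 | 7.3 | 17.8 |
| 6.00 | 11.4 | 17.1 |
| 10.0 | 17.3 | 14.8 |
| 15.0 | 23.6 | 13.6 |
| 25.0 | 33.1 | 9.8 |
| 40.0 | 45.1 | 7.6 |
| 50.0 | 51.5 | 6.1 |

(readings scatter by 0.5 percentage points)

1. share of isomer of the product in isomer of the product plus target at 2.0 s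
2. share of isomer of the product in isomer of the product plus target at 2.5 min
3. share of isomer of the product in isomer of the product plus target at 3.0 h
4. which of isomer of the product and target there is more of at 3.0 h

- the analysis behind the earlier runs scatters by 0.5 percentage points, standard deviation

I call substrate and other conformer together the pool. As fractions of the pool charged, x is isomer plus target, S is the pool left, one minus x, and R is the reagent left, ρ minus x, with ρ = 0.909. If x grows at a rate κSR, with κ a constant, S and R lose the same amount, so their difference stays fixed, and ln(S/R) climbs steadily at κ times that difference. My number is therefore Λ = ln(ρS/R), the logarithm of how far S/R has grown since the charge.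

The readings give Λ = 0.0341 at 4.00 min and 0.146 at 50.0 min, a slope of 0.00243 min⁻¹. The reading at 25.0 min gives 0.0781, against 0.0851 on that line. Carried to 3.0 h, the line gives Λ = 0.462, which leaves S = 21.3%.

One number is not enough, since Λ gives the amount used and not its split. A second number, B = target/(SR), reads 0.371 at 10.0 min and 0.432 at 50.0 min, while the target reading falls from 14.8% to 6.1%, so I treat the target as a fast pre-equilibrium. Taking the reading at 10.0 min, I get target 0.960% at 3.0 h and a share of 98.8%. At 2.5 min the line leaves S = 76.9% and a share of 16.1%. No reading stands near 2.0 s, so I reckon nothing there.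

The forecast, calling the target “a fast, reversible adduct”, gives 3%, 19% and 98.9%, with isomer of the product ahead, and my share at 2.5 min is lower than its figure.

The flask gives 6.09%, 20.8% and 98.9%, with isomer of the product at 78.7% and target at 0.862%.

    substrate ⇌ other conformer (K = 0.00150, k = 0.0150 s⁻¹)
    substrate + reagent ⇌ target (K = 170 L mol⁻¹, k = 19.0 L mol⁻¹ s⁻¹)
    reagent + other conformer → isomer of the product (k = 180 L mol⁻¹ s⁻¹)

This flask holds substrate 20.4% and other conformer 0.0304% at 3.0 h, where Λ left a pool of 21.3%. In the neighbouring flask the substrate charge is 8.0 × 10⁻⁴ M, so the pool is charged below the reagent and ρ becomes 2.00. Scaled by the difference of the charges, Λ turns negative, −2.31, and S/R shrinks, leaving a pool of 5.21%. At 3.0 h the neighbouring flask holds substrate 4.62%, other conformer 0.00680% and isomer of the product 94.6%.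

The numbers in the tables come from a simulation on assumed constants.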